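The earlier runs and the new flask stem from a simulated flask with made-up constants; the scatter is artificial.

Hold the making of target against its loss: in the north-west run target climbs to 23.1% by 15.0 h and stands near 23.5% at 20.0 h, while starting material keeps falling to 64.8%.

| flask | starting material | partner | second substrate | temperature | remark | time |
|---|---|---|---|---|---|---|
| north-west | 0.15 M | 0.10 M | 0.50 M | 40 °C | run made earlier |  |
| theta | 0.10 M | 0.100 M | 0.500 M | 40 °C |  | 2.5 d |
| beta | 0.10 M | 0.100 M | 0.500 M | 10 °C |  | 2.5 d |
| gamma | 0.10 M | 0.100 M | 0.500 M | 25 °C |  | 2.5 d |

north-west run (percent of the starting material charged)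

| time / h | target / % | starting material / % |
|---|---|---|
| 3.00 | 9.3 | 90.4 |
| 6.00 | 15.0 | 83.8 |
| 10.0 | 18.7 | 75.6 |
| 12.0 | 20.9 | 72.2 |
| 15.0 | 23.1 | 70.5 |
| 20.0 | 23.5 | 64.8 |

(each reading ± 1 percentage point)

- the earlier runs do not show what temperature does; that part of a forecast is a guess

- the best flask by amount of target, in percent of the starting material charged; "all alike" if 1.5 percentage points covers them all (theta / beta / gamma / all alike)
- amount of target at the end, in percent of the starting material charged, theta
- amount of target at the end, in percent of the starting material charged, beta
- amount of target at the end, in percent of the starting material charged, gamma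

Write the balance of partner, the limiting reagent of that run: taking starting material as its one consumer, the charge less the starting material consumed leaves 0.0472 M at the last reading. The integrated second-order law then reads k = 0.317 L mol⁻¹ h⁻¹. Now set the balance of target to zero. Making, k[starting material][partner], equals loss, k_L[target], so the last reading gives k/k_L = 7.68 L mol⁻¹. Multiply by the charge of partner to get the stall number, 0.768, the ratio [target]/[starting material] at which target would stand still with partner at full charge.

Read theta off it. With equal charges, let a be the fraction left of each; target stalls when its fraction equals N·a². Counting reacted starting material as target gives a = 0.663, so I put the top of target in theta below 33.7%, a figure that ignores loss. That stall needs k[partner]t = 0.509, but theta reaches 1.90, so theta runs well past it. There the stall line stands at 9.13%, and falling target lags above that, so I expect the low teens or a little more.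

One number isn't enough: beta and gamma change both k and k_L by unknown amounts. Slowing the making 3.73-fold with N held would put the end of theta at the stall, and I guess gamma comes closest to that.

The forecast picks gamma, with 20% for theta, 14% for beta and 28% for gamma, and says “Temperature is a guess”.

The flasks give 16.6% in theta, 14.1% in beta and 31.5% in gamma, so gamma holds most.

    starting material + partner → target (k = 0.370 L mol⁻¹ h⁻¹, Ea = 63.0 kJ mol⁻¹)
    second substrate + partner → second product (k = 0.0350 L mol⁻¹ h⁻¹, Ea = 85.0 kJ mol⁻¹)
    target ⇌ isomer of the product (K = 29.0, k = 0.00220 h⁻¹, Ea = 118 kJ mol⁻¹, ΔH = 41.0 kJ mol⁻¹)
    2 starting material → homo dimer (k = 3.10 × 10⁻⁴ L mol⁻¹ h⁻¹, Ea = 97.0 kJ mol⁻¹)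
    target → over-reaction product (k = 0.0270 h⁻¹, Ea = 95.0 kJ mol⁻¹)
    (constants at 40 °C)

Put theta's end state into the balance: making over loss, with the stall number read at 20.0 h, comes to 0.204, so by this reckoning target in theta is used up faster than it is made, with 9.74% of the partner left and 34.9% standing as over-reaction product. In gamma at the asked time target is made 2.38 times faster than it is used up, with 49.1% of the partner left and 5.16% as over-reaction product.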